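**Retrosynthetic overview**

1. The target is numbered as a 6,8-dioxabicyclo[3.2.2]nonan-7-one: C1 (quaternary, α to the lactone C7=O), C2 (CHOH), C3, C4, C5 (C–CH3, lactone O6), ether O8, C9 (CH bearing the neryl-type chain). The C1 side chain is cut at its CH2–CH= bond (B-alkyl Suzuki coupling of a C1-vinyl group with a (Z)-iodoallyl ether); the C9 side chain comes intact from nerol.
2. The core is cut at C1–C2 and O8–C1. Both bonds form in one operation when a diazo keto ester, tethered through the tertiary C5 oxygen, is decomposed next to a 6-alkoxytetrahydropyran: oxonium ylide formation, then a Stevens [1,2]-shift.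
3. Enabling feature: in the tetrahydropyran precursor (O1, C2–C6) the ring oxygen O1 is 1,3 to the tertiary C3 ester oxygen (six-membered ylide), and its neighbour C6 is an acetal carbon, the only group on O+ able to migrate. The carbenoid carbon is inserted between O1 and C6, so the tetrahydropyran becomes the oxepane O8–C9–C5–C4–C3–C2–C1 while the 1,4-dioxan-2-one ring closes; the acetal PMBO group ends as the C2 hydroxyl.
4. The tetrahydropyran comes from an (S)-furyl carbinol by Achmatowicz ring expansion, Pd-glycosylation, methyl addition to the enone and diimide reduction.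
5. Ring order: furan, then pyranone, then (key step) dioxanone closure with tetrahydropyran-to-oxepane expansion, giving the bicyclic lactone.

Key step: step 14

Remark: the migrating acetal carbon is assumed to keep its configuration in the [1,2]-shift, as is usual when recombination occurs inside a bridged frame; the C2 configuration of the target rests on this. PMB = 4-methoxybenzyl.

**Step 1**
Reactants: 1 nerol
Product: 2 1-({[(2Z)-3,7-dimethylocta-2,6-dien-1-yl]oxy}methyl)-4-methoxybenzene (neryl PMB ether)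
Conditions: NaH, 4-methoxybenzyl chloride, Bu4NI (cat.), THF/DMF, 0 °C to rt
Reagents that add atoms: 4-methoxybenzyl chloride, COc1ccc(CCl)cc1
Why: Williamson etherification of the primary allylic alkoxide leaves the Z-alkene untouched, and PMB is chosen so that all three hydroxyls can be freed in one oxidative step at the end.

**Step 2**
Reactants: 2 neryl PMB ether
Product: 3 3-{(3Z)-5-[(4-methoxybenzyl)oxy]-3-methylpent-3-en-1-yl}-2,2-dimethyloxirane (racemic at the oxirane CH)
Conditions: mCPBA (1.0 equiv), CH2Cl2, −20 to 0 °C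
Reagents that add atoms: 3-chloroperoxybenzoic acid, OOC(=O)c1cccc(Cl)c1
Why: Prilezhaev epoxidation should select the remote, more electron-rich 6,7-alkene over the 2,3-alkene, which is deactivated by the allylic ether oxygen; the new stereocentre is destroyed in step 3.

**Step 3**
Reactants: 3 epoxide
Product: 5 (4Z)-6-[(4-methoxybenzyl)oxy]-4-methylhex-4-enal, via the 6,7-diol 4 (not isolated)
Conditions: H5IO6, THF/H2O, 0 °C
Reagents that add atoms: none
Why: Acid-mediated epoxide hydrolysis (water attacks the tertiary carbon) followed by periodate glycol cleavage (Malaprade reaction) releases acetone and the aldehyde carrying the intact Z-allylic ether chain.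

**Step 4**
Reactants: 5 aldehyde; 6 furan
Product: 8 racemic (4Z)-1-(furan-2-yl)-6-[(4-methoxybenzyl)oxy]-4-methylhex-4-en-1-ol, via 2-lithiofuran 7 (not isolated)
Conditions: furan, n-BuLi, THF, 0 °C; then 5, −78 °C; H2O quench
Reagents that add atoms: none
Why: C2-lithiation of furan and 1,2-addition of the aryllithium to the aldehyde form the C9–C5 bond of the future core.

**Step 5**
Reactants: 8 racemic furyl carbinol
Product: 9 (4Z)-1-(furan-2-yl)-6-[(4-methoxybenzyl)oxy]-4-methylhex-4-en-1-one
Conditions: Dess–Martin periodinane, CH2Cl2, rt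
Reagents that add atoms: none
Why: Dess–Martin oxidation of the secondary carbinol is mild enough to spare the furan, the Z-alkene and the PMB ether.

**Step 6**
Reactants: 9 furyl ketone
Product: 10 (1S,4Z)-1-(furan-2-yl)-6-[(4-methoxybenzyl)oxy]-4-methylhex-4-en-1-ol
Conditions: RuCl[(S,S)-TsDPEN](p-cymene) (cat.), HCO2H/Et3N, rt
Reagents that add atoms: none
Why: Noyori asymmetric transfer hydrogenation treats the 2-furyl ketone like an aryl alkyl ketone, so the (S,S)-ligand should deliver the (S)-carbinol, which becomes C9 of the target.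

**Step 7**
Reactants: 10 (S)-furyl carbinol
Product: 11 (2S)-6-hydroxy-2-{(3Z)-5-[(4-methoxybenzyl)oxy]-3-methylpent-3-en-1-yl}-2H-pyran-3(6H)-one (mixture of C6 anomers)
Conditions: N-bromosuccinimide, NaHCO3, THF/H2O, 0 °C
Reagents that add atoms: water, O
Why: Achmatowicz oxidative ring expansion (bromonium attack at furan C5, hydrolytic opening to the Z-enedione, re-closure of the carbinol oxygen onto the aldehyde) does not touch the carbinol centre, and the furan is far more nucleophilic than the trisubstituted alkene or the anisole ring.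

**Step 8**
Reactants: 11 pyranone lactol
Product: 12 tert-butyl (2S,6S)-6-{(3Z)-5-[(4-methoxybenzyl)oxy]-3-methylpent-3-en-1-yl}-5-oxo-5,6-dihydro-2H-pyran-2-yl carbonate (carbonate trans to the side chain)
Conditions: Boc2O, DMAP (cat.), CH2Cl2, −78 °C
Reagents that add atoms: di-tert-butyl dicarbonate, CC(C)(C)OC(=O)OC(=O)OC(C)(C)C
Why: Low-temperature acylation of the equilibrating lactol should favour the axial, anomerically stabilised trans carbonate; the cis anomer is removed by chromatography.

**Step 9**
Reactants: 12 trans carbonate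
Product: 13 (2S,6R)-6-[(4-methoxybenzyl)oxy]-2-{(3Z)-5-[(4-methoxybenzyl)oxy]-3-methylpent-3-en-1-yl}-2H-pyran-3(6H)-one (2,6-trans)
Conditions: Pd2(dba)3·CHCl3 (cat.), PPh3, 4-methoxybenzyl alcohol, CH2Cl2, 0 °C
Reagents that add atoms: 4-methoxybenzyl alcohol, COc1ccc(CO)cc1
Why: Pd-catalysed allylic substitution (Tsuji–Trost type glycosylation): zerovalent palladium ionises the anomeric carbonate with inversion and the alcohol attacks the π-allyl anti to the metal, so net retention gives the 2,6-trans acetal.

**Step 10**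
Reactants: 13 trans PMB pyranone
Product: 14 (2S,3R,6R)-6-[(4-methoxybenzyl)oxy]-2-{(3Z)-5-[(4-methoxybenzyl)oxy]-3-methylpent-3-en-1-yl}-3-methyl-3,6-dihydro-2H-pyran-3-ol (methyl cis to the C2 chain and trans to the C6 PMBO group)
Conditions: MeLi, CeCl3, THF, −78 °C; H2O quench
Reagents that add atoms: methyllithium, [Li]C
Why: The weakly basic organocerium adds 1,2 without enolising C2; axial attack anti to the pseudo-axial anomeric PMBO group, as in Luche reductions of such trans-pyranones, should set the (3R) tertiary carbinol (C5 of the target).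

**Step 11**
Reactants: 14 allylic tertiary alcohol
Product: 15 (2S,3R,6R)-6-[(4-methoxybenzyl)oxy]-2-{(3Z)-5-[(4-methoxybenzyl)oxy]-3-methylpent-3-en-1-yl}-3-methyloxan-3-ol
Conditions: 2-nitrobenzenesulfonohydrazide, Et3N, CH2Cl2, rt
Reagents that add atoms: none
Why: Diimide generated from the sulfonyl hydrazide reduces the cis-disubstituted ring alkene much faster than the trisubstituted side-chain alkene and cannot hydrogenolyse PMB; saturating the ring also rules out a Carroll rearrangement in step 12.

**Step 12**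
Reactants: 15 tertiary alcohol
Product: 16 (2S,3R,6R)-6-[(4-methoxybenzyl)oxy]-2-{(3Z)-5-[(4-methoxybenzyl)oxy]-3-methylpent-3-en-1-yl}-3-methyloxan-3-yl 3-oxobutanoate
Conditions: 2,2,6-trimethyl-4H-1,3-dioxin-4-one, toluene, 110 °C
Reagents that add atoms: 2,2,6-trimethyl-4H-1,3-dioxin-4-one, CC1=CC(=O)OC(C)(C)O1
Why: Thermal retro-hetero-Diels–Alder fragmentation of the dioxinone gives acetylketene, which acylates even tertiary alcohols under neutral conditions that leave the acetal intact.

**Step 13**
Reactants: 16 acetoacetate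
Product: 17 (2S,3R,6R)-6-[(4-methoxybenzyl)oxy]-2-{(3Z)-5-[(4-methoxybenzyl)oxy]-3-methylpent-3-en-1-yl}-3-methyloxan-3-yl 2-diazo-3-oxobutanoate
Conditions: 4-acetamidobenzenesulfonyl azide, Et3N, MeCN, 0 °C to rt
Reagents that add atoms: 4-acetamidobenzenesulfonyl azide, CC(=O)Nc1ccc(cc1)S(=O)(=O)N=[N+]=[N-]
Why: Regitz diazo transfer to the active methylene of the β-keto ester is mild and base-catalysed.

**Step 14**
Reactants: 17 diazo keto ester
Product: 20 (1S,2S,5R,9S)-1-acetyl-2-[(4-methoxybenzyl)oxy]-9-{(3Z)-5-[(4-methoxybenzyl)oxy]-3-methylpent-3-en-1-yl}-5-methyl-6,8-dioxabicyclo[3.2.2]nonan-7-one, via copper carbenoid 18 (not isolated), via bridged oxonium ylide 19 (not isolated)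
Conditions: Cu(hfacac)2 (cat.; hfacac = CF3COCHCOCF3), ClCH2CH2Cl, reflux, slow addition of 17 at high dilution
Reagents that add atoms: none
Why: Divalent copper decomposes the diazo keto ester to an electrophilic carbenoid; after ring flip of the tetrahydropyran to the chair with the C3 acyloxy group axial, the ring oxygen O1 (1,3 to that ester oxygen) adds to the carbenoid carbon and closes the 1,4-dioxan-2-one ring by O–C bond formation (six-membered, bridged oxonium ylide 19). The acetal carbon C6, the only substituent on O+ that can stabilise radical or oxocarbenium character through its PMBO group, then migrates from O+ to the ylide carbon (Stevens [1,2]-shift), which inserts the former carbenoid carbon between O1 and C6 and turns the six-membered tetrahydropyran into the seven-membered oxepane without a separate ring closure. The closest known reaction type is the copper- or rhodium-catalysed oxonium ylide formation/[1,2]-shift ring expansion of cyclic acetals carrying tethered diazoketones or α-diazo β-keto esters. The new quaternary centre C1 is a bridgehead whose configuration is dictated by the C5 centre through the ester tether, and the migrating carbon should keep its configuration because recombination inside the bridged frame is faster than rotation, so the 2,6-trans (6R) acetal gives the (2S) PMB ether. The step needs ylide formation to beat 1,5-C–H insertion at C2–H, carbene dimerisation and attack at other oxygens: Cu(hfacac)2 favours ylide over insertion chemistry, every other ether oxygen would need an eight-membered or larger ylide, slow addition at high dilution suppresses dimerisation, and the oxonium carries no allyl group so no [2,3]-shift can intervene. Of the two carbons on O+ only the acetal carbon should migrate, since the secondary alkyl carbon C2 has no stabilising group.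

**Step 15**
Reactants: 20 bicyclic keto lactone
Product: 21 1-[(1S,2S,5R,9S)-2-[(4-methoxybenzyl)oxy]-9-{(3Z)-5-[(4-methoxybenzyl)oxy]-3-methylpent-3-en-1-yl}-5-methyl-7-oxo-6,8-dioxabicyclo[3.2.2]nonan-1-yl]ethenyl trifluoromethanesulfonate
Conditions: KN(SiMe3)2, PhNTf2, THF, −78 °C; aq. NH4Cl
Reagents that add atoms: N-phenylbis(trifluoromethanesulfonimide), O=S(=O)(N(c1ccccc1)S(=O)(=O)C(F)(F)F)C(F)(F)F
Why: Kinetic deprotonation can only occur at the methyl group (the lactone α-carbon is a quaternary bridgehead) and O-triflation of the enolate gives the enol triflate.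

**Step 16**
Reactants: 21 enol triflate
Product: 22 (1R,2S,5R,9S)-1-ethenyl-2-[(4-methoxybenzyl)oxy]-9-{(3Z)-5-[(4-methoxybenzyl)oxy]-3-methylpent-3-en-1-yl}-5-methyl-6,8-dioxabicyclo[3.2.2]nonan-7-one
Conditions: Pd(OAc)2 (cat.), PPh3, HCO2H, Bu3N, DMF, 60 °C
Reagents that add atoms: none
Why: Pd-catalysed formate reduction of the vinyl triflate (oxidative addition, formate exchange, decarboxylation, reductive elimination) gives the vinyl group while lactone, PMB ethers and the trisubstituted alkene are inert.

**Step 17**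
Reactants: 23 propargyl alcohol
Product: 25 (2Z)-3-iodo-2-methylprop-2-en-1-ol, via the (Z)-vinylmagnesium alkoxide 24 (not isolated)
Conditions: MeMgBr (excess), CuI (cat.), THF/Et2O, −10 °C to rt; then I2, 0 °C; aqueous work-up
Reagents that add atoms: methylmagnesium bromide, C[Mg]Br; iodine, II
Why: Copper-catalysed, alkoxide-directed anti-carbomagnesiation of the alkyne gives the chelated (Z)-vinylmagnesium species, and iodinolysis with retention fixes iodine cis to the CH2O group.

**Step 18**
Reactants: 25 (Z)-iodo alcohol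
Product: 26 1-({[(2Z)-3-iodo-2-methylprop-2-en-1-yl]oxy}methyl)-4-methoxybenzene
Conditions: NaH, 4-methoxybenzyl chloride, Bu4NI (cat.), THF/DMF, 0 °C
Reagents that add atoms: 4-methoxybenzyl chloride, COc1ccc(CCl)cc1
Why: Williamson etherification; the vinyl iodide has no β-hydrogen on the substituted carbon, so dehydrohalogenation cannot compete.

**Step 19**
Reactants: 22 vinyl lactone; 26 (Z)-vinyl iodide
Product: 28 (1R,2S,5R,9S)-2-[(4-methoxybenzyl)oxy]-1-{(3Z)-5-[(4-methoxybenzyl)oxy]-4-methylpent-3-en-1-yl}-9-{(3Z)-5-[(4-methoxybenzyl)oxy]-3-methylpent-3-en-1-yl}-5-methyl-6,8-dioxabicyclo[3.2.2]nonan-7-one, via the B-alkyl-9-BBN adduct 27 (not isolated)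
Conditions: 9-BBN, THF, rt; then 26, Pd(dppf)Cl2 (cat.), AsPh3, Cs2CO3, DMF/H2O, rt
Reagents that add atoms: none
Why: 9-BBN adds anti-Markovnikov only to the monosubstituted alkene (the trisubstituted alkene is inert at rt), and the B-alkyl Suzuki–Miyaura coupling proceeds with retention at the vinyl iodide, fixing the Z geometry of the C1 side chain.

**Step 20**
Reactants: 28 tris-PMB ether
Product: 29 (1R,2S,5R,9S)-2-hydroxy-1-[(3Z)-5-hydroxy-4-methylpent-3-en-1-yl]-9-[(3Z)-5-hydroxy-3-methylpent-3-en-1-yl]-5-methyl-6,8-dioxabicyclo[3.2.2]nonan-7-one (target)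
Conditions: DDQ, CH2Cl2/pH 7 buffer, 0 °C
Reagents that add atoms: none
Why: Oxidative PMB cleavage (benzylic hydride abstraction by DDQ, hydrolysis of the oxocarbenium) should free all three hydroxyls at once under buffered conditions that spare the lactone and the Z-allylic alcohols.

**Compound list**

1 | nerol, (2Z)-3,7-dimethylocta-2,6-dien-1-ol | CC(C)=CCC/C(C)=C\CO | starting material
2 | neryl PMB ether | CC(C)=CCC/C(C)=C\COCc1ccc(OC)cc1 | intermediate
3 | 6,7-epoxyneryl PMB ether (racemic at the oxirane CH) | CC1(C)OC1CC/C(C)=C\COCc2ccc(OC)cc2 | intermediate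
4 | (6Z)-8-[(4-methoxybenzyl)oxy]-2,6-dimethyloct-6-ene-2,3-diol (not isolated) | CC(C)(O)C(O)CC/C(C)=C\COCc1ccc(OC)cc1 | intermediate
5 | (4Z)-6-[(4-methoxybenzyl)oxy]-4-methylhex-4-enal | O=CCC/C(C)=C\COCc1ccc(OC)cc1 | intermediate
6 | furan | c1ccoc1 | starting material
7 | 2-lithiofuran (not isolated) | [Li]c1ccco1 | intermediate
8 | racemic (4Z)-1-(furan-2-yl)-6-[(4-methoxybenzyl)oxy]-4-methylhex-4-en-1-ol | OC(CC/C(C)=C\COCc1ccc(OC)cc1)c2ccco2 | intermediate
9 | (4Z)-1-(furan-2-yl)-6-[(4-methoxybenzyl)oxy]-4-methylhex-4-en-1-one | O=C(CC/C(C)=C\COCc1ccc(OC)cc1)c2ccco2 | intermediate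
10 | (1S,4Z)-1-(furan-2-yl)-6-[(4-methoxybenzyl)oxy]-4-methylhex-4-en-1-ol | O[C@@H](CC/C(C)=C\COCc1ccc(OC)cc1)c2ccco2 | intermediate
11 | (2S)-6-hydroxy-2-{(3Z)-5-[(4-methoxybenzyl)oxy]-3-methylpent-3-en-1-yl}-2H-pyran-3(6H)-one (anomers) | O1[C@@H](CC/C(C)=C\COCc2ccc(OC)cc2)C(=O)C=CC1O | intermediate
12 | trans tert-butyl carbonate of 11, (2S,6S) | O1[C@@H](CC/C(C)=C\COCc2ccc(OC)cc2)C(=O)C=C[C@@H]1OC(=O)OC(C)(C)C | intermediate
13 | (2S,6R)-6-PMBO-2-substituted 2H-pyran-3(6H)-one (2,6-trans) | O1[C@@H](CC/C(C)=C\COCc2ccc(OC)cc2)C(=O)C=C[C@@H]1OCc3ccc(OC)cc3 | intermediate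
14 | (2S,3R,6R)-3-methyl-3,6-dihydro-2H-pyran-3-ol | O1[C@@H](CC/C(C)=C\COCc2ccc(OC)cc2)[C@](C)(O)C=C[C@@H]1OCc3ccc(OC)cc3 | intermediate
15 | (2S,3R,6R)-3-methyloxan-3-ol | O1[C@@H](CC/C(C)=C\COCc2ccc(OC)cc2)[C@](C)(O)CC[C@@H]1OCc3ccc(OC)cc3 | intermediate
16 | 3-oxobutanoate of 15 | O1[C@@H](CC/C(C)=C\COCc2ccc(OC)cc2)[C@](C)(OC(=O)CC(C)=O)CC[C@@H]1OCc3ccc(OC)cc3 | intermediate
17 | 2-diazo-3-oxobutanoate of 15 | O1[C@@H](CC/C(C)=C\COCc2ccc(OC)cc2)[C@](C)(OC(=O)C(=[N+]=[N-])C(C)=O)CC[C@@H]1OCc3ccc(OC)cc3 | intermediate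
18 | copper carbenoid from 17 (ligands omitted; not isolated) | O1[C@@H](CC/C(C)=C\COCc2ccc(OC)cc2)[C@](C)(OC(=O)C(=[Cu])C(C)=O)CC[C@@H]1OCc3ccc(OC)cc3 | intermediate
19 | bridged oxonium ylide (not isolated) | [O+]12[C@@H](CC/C(C)=C\COCc3ccc(OC)cc3)[C@](C)(OC(=O)[C-]1C(C)=O)CC[C@@H]2OCc4ccc(OC)cc4 | intermediate
20 | (1S,2S,5R,9S)-1-acetyl bicyclic lactone | CC(=O)[C@@]12O[C@@H](CC/C(C)=C\COCc3ccc(OC)cc3)[C@@](C)(CC[C@@H]1OCc4ccc(OC)cc4)OC2=O | intermediate
21 | (1S,2S,5R,9S) enol triflate | C=C(OS(=O)(=O)C(F)(F)F)[C@@]12O[C@@H](CC/C(C)=C\COCc3ccc(OC)cc3)[C@@](C)(CC[C@@H]1OCc4ccc(OC)cc4)OC2=O | intermediate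
22 | (1R,2S,5R,9S)-1-ethenyl bicyclic lactone | C=C[C@@]12O[C@@H](CC/C(C)=C\COCc3ccc(OC)cc3)[C@@](C)(CC[C@@H]1OCc4ccc(OC)cc4)OC2=O | intermediate
23 | propargyl alcohol, prop-2-yn-1-ol | C#CCO | starting material
24 | (Z)-vinylmagnesium alkoxide (not isolated) | C/C(=C/[Mg]Br)CO[Mg]Br | intermediate
25 | (2Z)-3-iodo-2-methylprop-2-en-1-ol | C/C(=C/I)CO | intermediate
26 | PMB ether of 25 | C/C(=C/I)COCc1ccc(OC)cc1 | intermediate
27 | B-alkyl-9-BBN adduct of 22 (not isolated) | C1CC2CCCC(C1)B2CC[C@@]34O[C@@H](CC/C(C)=C\COCc5ccc(OC)cc5)[C@@](C)(CC[C@@H]3OCc6ccc(OC)cc6)OC4=O | intermediate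
28 | (1R,2S,5R,9S) tris-PMB ether of the target | C/C(=C/CC[C@@]12O[C@@H](CC/C(C)=C\COCc3ccc(OC)cc3)[C@@](C)(CC[C@@H]1OCc4ccc(OC)cc4)OC2=O)COCc5ccc(OC)cc5 | intermediate
29 | (1R,2S,5R,9S)-2-hydroxy-1-[(3Z)-5-hydroxy-4-methylpent-3-en-1-yl]-9-[(3Z)-5-hydroxy-3-methylpent-3-en-1-yl]-5-methyl-6,8-dioxabicyclo[3.2.2]nonan-7-one | C/C(=C/CC[C@@]12O[C@@H](CC/C(C)=C\CO)[C@@](C)(CC[C@@H]1O)OC2=O)CO | target

**Step count**

Total: 20 steps. Longest linear sequence: 18 steps (steps 1–16, 19 and 20, from nerol); steps 17 and 18 make the coupling partner.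

**Steps most likely to fail and fallbacks**

Step 14. The carbenoid may be consumed before the tetrahydropyran reaches the chair with the axial acyloxy group (1,5-C–H insertion at C2–H, dimerisation). The doubly stabilised ylide may also collapse by [1,4]-migration of the acetal carbon to the enolate oxygen instead of C–C recombination, or the migrating centre may partly lose its configuration. The fallback sets out from 17. Reduction of the ketone with NaBH4 (MeOH, 0 °C) should give the 2-diazo-3-hydroxybutanoate F1 (carbinol epimers), and dehydration with POCl3/Et3N (CH2Cl2, 0 °C) the 2-diazobut-3-enoate F2. Decomposition of F2 with Rh2(OAc)4 (CH2Cl2, rt, slow addition) should pass through the rhodium vinylcarbenoid F3 and the vinyl-substituted oxonium ylide F4 and, by the same [1,2]-shift, give 22 directly, where the route is rejoined (steps 15 and 16 fall away). The donor/acceptor carbenoid lives longer and its ylide has no ketone oxygen to accept the migrating carbon.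

Step 19. The bridged lactone may be opened by aqueous base, or the hindered alkylborane may protodeboronate during a slow transmetalation. The fallback sets out from 22. Hydroboration as before gives 27, which is oxidised with NaBO3·4H2O to the primary alcohol F5. I2/PPh3/imidazole converts F5 into the iodide F6, and Zn dust/LiCl (THF) gives the alkylzinc iodide F7. Base-free Negishi coupling of F7 with 26 (Pd(PPh3)4, THF, rt) should give 28, where the route is rejoined.

Step 7. The bromonium source may lose chemoselectivity (bromohydrin formation at the trisubstituted alkene, bromination of the anisole ring). The fallback sets out from racemic 8 and uses Sharpless kinetic-resolution conditions: Ti(OiPr)4, L-(+)-diisopropyl tartrate, t-BuOOH, CH2Cl2, −20 °C, run to about half conversion. The titanium–tartrate peroxide is delivered only to the furyl carbinol, and the fast-reacting (S)-enantiomer should undergo the oxidative ring expansion to 11, where the route is rejoined (steps 5 and 6 fall away). The slow-reacting (R)-alcohol F8 is left behind and can be recycled by oxidation to 9.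

**Further compounds**

F1 | step 14 | (2S,3R,6R)-oxan-3-yl 2-diazo-3-hydroxybutanoate (carbinol epimers) | O1[C@@H](CC/C(C)=C\COCc2ccc(OC)cc2)[C@](C)(OC(=O)C(=[N+]=[N-])C(C)O)CC[C@@H]1OCc3ccc(OC)cc3
F2 | step 14 | (2S,3R,6R)-oxan-3-yl 2-diazobut-3-enoate | O1[C@@H](CC/C(C)=C\COCc2ccc(OC)cc2)[C@](C)(OC(=O)C(=[N+]=[N-])C=C)CC[C@@H]1OCc3ccc(OC)cc3
F3 | step 14 | rhodium vinylcarbenoid from F2 (ligands omitted; not isolated) | O1[C@@H](CC/C(C)=C\COCc2ccc(OC)cc2)[C@](C)(OC(=O)C(=[Rh])C=C)CC[C@@H]1OCc3ccc(OC)cc3
F4 | step 14 | vinyl-substituted bridged oxonium ylide (not isolated) | [O+]12[C@@H](CC/C(C)=C\COCc3ccc(OC)cc3)[C@](C)(OC(=O)[C-]1C=C)CC[C@@H]2OCc4ccc(OC)cc4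
F5 | step 19 | (1R,2S,5R,9S)-1-(2-hydroxyethyl) bicyclic lactone | OCC[C@@]12O[C@@H](CC/C(C)=C\COCc3ccc(OC)cc3)[C@@](C)(CC[C@@H]1OCc4ccc(OC)cc4)OC2=O
F6 | step 19 | (1R,2S,5R,9S)-1-(2-iodoethyl) bicyclic lactone | ICC[C@@]12O[C@@H](CC/C(C)=C\COCc3ccc(OC)cc3)[C@@](C)(CC[C@@H]1OCc4ccc(OC)cc4)OC2=O
F7 | step 19 | alkylzinc iodide from F6 (not isolated) | I[Zn]CC[C@@]12O[C@@H](CC/C(C)=C\COCc3ccc(OC)cc3)[C@@](C)(CC[C@@H]1OCc4ccc(OC)cc4)OC2=O
F8 | step 7 | (1R,4Z)-1-(furan-2-yl)-6-[(4-methoxybenzyl)oxy]-4-methylhex-4-en-1-ol (unreacted enantiomer) | O[C@H](CC/C(C)=C\COCc1ccc(OC)cc1)c2ccco2
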